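**Plan** (primed locants = side-chain carbons counted from ring carbon C5)
- Retrosynthesis: cut C9'=C10' (Julia–Kocienski) and C7'=C8' (cross-metathesis) in the side chain, then the ring bond O2–C3, then C2=C3 of the enoate (Peterson), then the tertiary C5–OO bond (back to an oxetane C–O bond).
- Enabling feature: in the 1,2-dioxolane (O1–O2–C3–C4–C5) O2 lies β to the ester carbonyl (O2–C3–CH2–C=O), so O2–C3 is the retron of conjugate addition of a C5 hydroperoxide to a 3-methylalk-2-enoate; both peroxide carbons are fully substituted.
- Forward order: dec-9-en-2-one → (E)-allylic alcohol → epoxy alcohol → 1,3-diol → oxetane → masked tertiary hydroperoxide → methyl ketone → enoate → the only ring (dioxolane) → enal → triene.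
- Stereochemistry: C5 from Sharpless epoxidation with D-(−)-diethyl tartrate, retained through hydride opening and oxetane closure, inverted once in the perhydrolysis. C3 from 1,3-induction in the ring closure, with separation of the epimer. 7E from metathesis, 9E from the sulfone olefination, 12Z from (3Z)-hex-3-en-1-ol.

Key step: step 13

Assumption: the enoate geometry of 18 and 19 is lost when C3 becomes sp3 in step 13, so only the (2E)-isomers are numbered and co-formed (2Z)-isomers need not be removed; anions formed by simple deprotonation are treated as ionised forms of the numbered compounds.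

**Step 1**
Reactants: 1 dec-9-en-2-one; 2 triethyl phosphonoacetate
Product: 3 ethyl (2E)-3-methylundeca-2,10-dienoate
Conditions: NaH, THF, 0 °C to reflux; chromatography to remove the (2Z)-isomer
Reagents that add atoms: none
Why: Horner–Wadsworth–Emmons olefination of a methyl ketone with a stabilised phosphonate anion should favour the (E)-ester; the minor (Z)-ester is removed here because after step 3 it would give the opposite configuration at the tertiary carbon.

**Step 2**
Reactants: 3 ethyl (2E)-3-methylundeca-2,10-dienoate
Product: 4 (2E)-3-methylundeca-2,10-dien-1-ol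
Conditions: iBu2AlH (2.2 equiv), CH2Cl2, −78 to 0 °C; aqueous potassium sodium tartrate work-up
Reagents that add atoms: none
Why: 1,2-reduction of the conjugated ester by iBu2AlH gives the allylic alcohol and leaves both alkenes and the alkene geometry untouched.

**Step 3**
Reactants: 4 (2E)-3-methylundeca-2,10-dien-1-ol
Product: 5 [(2R,3R)-3-methyl-3-(oct-7-en-1-yl)oxiran-2-yl]methanol
Conditions: Ti(OiPr)4 (10 mol%), D-(−)-diethyl tartrate (12 mol%), t-BuOOH, 4 Å molecular sieves, CH2Cl2, −20 °C
Reagents that add atoms: tert-butyl hydroperoxide, CC(C)(C)OO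
Why: Sharpless asymmetric epoxidation: the catalyst formed from Ti(OiPr)4 and the D-(−)-tartrate delivers oxygen to the face of the (E)-allylic alcohol that gives the (2R,3R)-epoxide (the mirror image of the outcome established for geraniol with the L-(+)-ester), which sets the tertiary C–O stereocentre, while the terminal alkene lacks a directing hydroxyl and stays intact.

**Step 4**
Reactants: 5 [(2R,3R)-3-methyl-3-(oct-7-en-1-yl)oxiran-2-yl]methanol
Product: 6 (3R)-3-methylundec-10-ene-1,3-diol
Conditions: NaAlH2(OCH2CH2OMe)2, THF, 0 °C to rt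
Reagents that add atoms: none
Why: Regioselective reductive opening of a 2,3-epoxy alcohol: the aluminate formed at the hydroxyl delivers hydride intramolecularly to C2, so the tertiary C3–O bond and its configuration are kept and the 1,3-diol results.

**Step 5**
Reactants: 6 (3R)-3-methylundec-10-ene-1,3-diol
Product: 8 (2R)-2-methyl-2-(oct-7-en-1-yl)oxetane, via monotosylate 7 (not isolated)
Conditions: n-BuLi (1.0 equiv), THF, 0 °C; TsCl (1.0 equiv), 0 °C to rt; n-BuLi (1.0 equiv), 0 to 60 °C
Reagents that add atoms: none
Why: One-pot intramolecular Williamson etherification: the primary hydroxyl is sulfonylated selectively and the tertiary alkoxide closes the oxetane by 4-exo-tet displacement at the primary carbon, so no bond to the stereocentre is broken and it stays (R).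

**Step 6**
Reactants: 8 (2R)-2-methyl-2-(oct-7-en-1-yl)oxetane
Product: 9 (3S)-3-hydroperoxy-3-methylundec-10-en-1-ol
Conditions: anhydrous H2O2 in Et2O (excess), Me3SiOTf (cat.), Et2O, −78 to 0 °C
Reagents that add atoms: hydrogen peroxide, OO
Why: Lewis-acid-mediated perhydrolysis of a 2,2-disubstituted oxetane: silylation of the ring oxygen lets H2O2 attack the more substituted carbon from the rear in a loose SN2-type opening, so the new C–O bond forms with inversion and (R)-8 should give (S)-9.

**Step 7**
Reactants: 9 (3S)-3-hydroperoxy-3-methylundec-10-en-1-ol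
Product: 11 (3S)-3-[(2-methoxypropan-2-yl)peroxy]-3-methylundec-10-en-1-ol, via bis-ketal 10 (not isolated)
Conditions: 2-methoxypropene (excess), pyridinium p-toluenesulfonate (cat.), CH2Cl2, 0 °C; then MeOH, 0 °C, brief; Et3N quench
Reagents that add atoms: 2-methoxypropene, COC(C)=C
Why: Acid-catalysed ketalisation with the enol ether caps both OH and OOH, and brief methanolysis (chemoselective transketalisation) should then free only the alcohol, because a monoperoxyketal is markedly less acid-labile than the corresponding alkyl ketal.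

**Step 8**
Reactants: 11 (3S)-3-[(2-methoxypropan-2-yl)peroxy]-3-methylundec-10-en-1-ol
Product: 12 (3S)-3-[(2-methoxypropan-2-yl)peroxy]-3-methylundec-10-enal
Conditions: Dess–Martin periodinane, pyridine, CH2Cl2, 0 °C to rt
Reagents that add atoms: none
Why: Dess–Martin oxidation of the primary alcohol under buffered, non-basic conditions gives the β-peroxy aldehyde without the enolisation that could expel the peroxy group.

**Step 9**
Reactants: 12 (3S)-3-[(2-methoxypropan-2-yl)peroxy]-3-methylundec-10-enal; 13 methylmagnesium bromide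
Product: 14 (2RS,4S)-4-[(2-methoxypropan-2-yl)peroxy]-4-methyldodec-11-en-2-ol
Conditions: MeMgBr (1.1 equiv), THF, −78 °C; aqueous NH4Cl quench at −78 °C
Reagents that add atoms: none
Why: Grignard 1,2-addition to the aldehyde at −78 °C should be much faster than attack of MeMgBr on the hindered tertiary peroxyketal O–O bond or enolisation; the new carbinol centre is uncontrolled and is erased in step 10.

**Step 10**
Reactants: 14 (2RS,4S)-4-[(2-methoxypropan-2-yl)peroxy]-4-methyldodec-11-en-2-ol
Product: 15 (4S)-4-[(2-methoxypropan-2-yl)peroxy]-4-methyldodec-11-en-2-one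
Conditions: Dess–Martin periodinane, pyridine, CH2Cl2, 0 °C to rt
Reagents that add atoms: none
Why: Dess–Martin oxidation of the secondary alcohol gives the methyl ketone and converges both carbinol epimers on one compound.

**Step 11**
Reactants: 15 (4S)-4-[(2-methoxypropan-2-yl)peroxy]-4-methyldodec-11-en-2-one; 16 methyl 2-(trimethylsilyl)acetate
Product: 18 methyl (2E,5S)-5-[(2-methoxypropan-2-yl)peroxy]-3,5-dimethyltrideca-2,12-dienoate, via β-silyl alkoxide 17 (not isolated)
Conditions: LiN(iPr)2, 16, THF, −78 °C; then 15, −78 to −20 °C; cold aqueous NH4Cl quench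
Reagents that add atoms: none
Why: Peterson olefination: the lithium enolate of the α-silyl ester adds to the hindered methyl ketone at −78 °C and the adduct collapses with loss of lithium trimethylsilanolate; this kinetically controlled low-temperature olefination is preferred to a phosphonate olefination at ambient temperature because equilibrating base would enolise the ketone towards C4 and expel the β-peroxy group.

**Step 12**
Reactants: 18 methyl (2E,5S)-5-[(2-methoxypropan-2-yl)peroxy]-3,5-dimethyltrideca-2,12-dienoate
Product: 19 methyl (2E,5S)-5-hydroperoxy-3,5-dimethyltrideca-2,12-dienoate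
Conditions: AcOH–THF–H2O, rt
Reagents that add atoms: none
Why: Mild aqueous-acid hydrolysis of the peroxyketal (acetal hydrolysis) frees the tertiary hydroperoxide; the enoate and the O–O bond tolerate acetic acid and no base is present to start the cyclisation early.

**Step 13**
Reactants: 19 methyl (2E,5S)-5-hydroperoxy-3,5-dimethyltrideca-2,12-dienoate
Product: 20 methyl 2-[(3R,5S)-3,5-dimethyl-5-(oct-7-en-1-yl)-1,2-dioxolan-3-yl]acetate
Conditions: Et2NH (1 equiv), CF3CH2OH, rt; chromatographic separation of the C3 epimer
Reagents that add atoms: none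
Why: The amine deprotonates the tertiary hydroperoxide and the peroxy anion adds to C3 of the tethered 3-methyl-2-enoate, the resulting ester enolate being protonated by the trifluoroethanol medium. This is the intramolecular peroxy-Michael addition known for hydroperoxy enoates, which gives 1,2-dioxolane- and 1,2-dioxane-acetates under the same amine–fluoroalcohol conditions. The ring closes in a 5-exo-trig mode and O2–C3 is the only new skeletal bond. The new C3 stereocentre is controlled only by 1,3-induction from C5; since C5 carries a methyl and a primary alkyl group of similar size, a ratio near unity with an uncertain sense of bias must be expected. The required 3,5-trans isomer (acetate arm anti to the side chain, 3R,5S) is therefore secured by separation, and the unwanted epimer may be re-opened by retro-addition with a stronger base and cyclised again. Chemoselectivity rests on the substrate: the β,β-disubstituted enoate resists amine addition, neither peroxide carbon bears hydrogen so Kornblum–DeLaMare fragmentation is excluded, and the remote alkene is inert.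

**Step 14**
Reactants: 20 methyl 2-[(3R,5S)-3,5-dimethyl-5-(oct-7-en-1-yl)-1,2-dioxolan-3-yl]acetate; 21 (2E)-but-2-enal
Product: 22 methyl 2-[(3R,5S)-3,5-dimethyl-5-[(7E)-9-oxonon-7-en-1-yl]-1,2-dioxolan-3-yl]acetate
Conditions: 21 (5 equiv), second-generation Hoveyda–Grubbs catalyst RuCl2(H2IMes)(=CH–C6H4-2-OiPr) (5 mol%), CH2Cl2, 40 °C
Reagents that add atoms: none
Why: Olefin cross-metathesis between a terminal alkene and an electron-poor enal is selective for the cross product and should give the conjugated (E)-enal under thermodynamic control; the catalyst tolerates the fully substituted dialkyl peroxide and the ester.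

**Step 15**
Reactants: 23 (3Z)-hex-3-en-1-ol; 24 1,3-benzothiazole-2-thiol
Product: 25 2-{[(3Z)-hex-3-en-1-yl]sulfanyl}-1,3-benzothiazole
Conditions: PPh3, diisopropyl azodicarboxylate, THF, 0 °C to rt
Reagents that add atoms: none
Why: Mitsunobu thioetherification of the primary alcohol with the acidic heteroaryl thiol takes place at the carbinol carbon and leaves the (Z)-alkene untouched.

**Step 16**
Reactants: 25 2-{[(3Z)-hex-3-en-1-yl]sulfanyl}-1,3-benzothiazole
Product: 26 2-{[(3Z)-hex-3-en-1-yl]sulfonyl}-1,3-benzothiazole
Conditions: (NH4)6Mo7O24·4H2O (cat.), 30% aqueous H2O2, EtOH, 0 °C to rt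
Reagents that add atoms: hydrogen peroxide, OO
Why: Molybdate-catalysed sulfide-to-sulfone oxidation with H2O2 is far faster than epoxidation of the isolated (Z)-alkene.

**Step 17**
Reactants: 22 methyl 2-[(3R,5S)-3,5-dimethyl-5-[(7E)-9-oxonon-7-en-1-yl]-1,2-dioxolan-3-yl]acetate; 26 2-{[(3Z)-hex-3-en-1-yl]sulfonyl}-1,3-benzothiazole
Product: 28 methyl 2-[(3R,5S)-3,5-dimethyl-5-[(7E,9E,12Z)-pentadeca-7,9,12-trien-1-yl]-1,2-dioxolan-3-yl]acetate, via β-alkoxysulfone 27 (not isolated)
Conditions: NaN(SiMe3)2 (1.0 equiv relative to 26) added to 22 and 26 (1.2 equiv), THF, −78 °C to rt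
Reagents that add atoms: none
Why: Julia–Kocienski olefination: the metalated benzothiazolyl sulfone adds to the enal, and Smiles rearrangement with loss of SO2 and benzothiazolone forms the alkene, which with α,β-unsaturated aldehydes is expected to be mainly (E) and so completes the (7E,9E)-diene; adding the base to the sulfone–aldehyde mixture at −78 °C keeps it away from the ester α-hydrogens, and the (12Z)-alkene comes in unchanged from 23.

**Compound list**
1 | dec-9-en-2-one | CC(=O)CCCCCCC=C | starting material
2 | triethyl phosphonoacetate | CCOC(=O)CP(=O)(OCC)OCC | starting material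
3 | ethyl (2E)-3-methylundeca-2,10-dienoate | CCOC(=O)/C=C(\C)CCCCCCC=C | intermediate
4 | (2E)-3-methylundeca-2,10-dien-1-ol | OC/C=C(\C)CCCCCCC=C | intermediate
5 | [(2R,3R)-3-methyl-3-(oct-7-en-1-yl)oxiran-2-yl]methanol | OC[C@H]1O[C@]1(C)CCCCCCC=C | intermediate
6 | (3R)-3-methylundec-10-ene-1,3-diol | OCC[C@@](O)(C)CCCCCCC=C | intermediate
7 | (3R)-3-hydroxy-3-methylundec-10-en-1-yl 4-methylbenzenesulfonate | Cc1ccc(cc1)S(=O)(=O)OCC[C@@](O)(C)CCCCCCC=C | intermediate (not isolated)
8 | (2R)-2-methyl-2-(oct-7-en-1-yl)oxetane | C1CO[C@]1(C)CCCCCCC=C | intermediate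
9 | (3S)-3-hydroperoxy-3-methylundec-10-en-1-ol | OCC[C@](OO)(C)CCCCCCC=C | intermediate
10 | (9S)-11-[(2-methoxypropan-2-yl)oxy]-9-[(2-methoxypropan-2-yl)peroxy]-9-methylundec-1-ene | COC(C)(C)OCC[C@](OOC(C)(C)OC)(C)CCCCCCC=C | intermediate (not isolated)
11 | (3S)-3-[(2-methoxypropan-2-yl)peroxy]-3-methylundec-10-en-1-ol | OCC[C@](OOC(C)(C)OC)(C)CCCCCCC=C | intermediate
12 | (3S)-3-[(2-methoxypropan-2-yl)peroxy]-3-methylundec-10-enal | O=CC[C@](OOC(C)(C)OC)(C)CCCCCCC=C | intermediate
13 | methylmagnesium bromide | C[Mg]Br | starting material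
14 | (2RS,4S)-4-[(2-methoxypropan-2-yl)peroxy]-4-methyldodec-11-en-2-ol (both C2 epimers) | CC(O)C[C@](OOC(C)(C)OC)(C)CCCCCCC=C | intermediate
15 | (4S)-4-[(2-methoxypropan-2-yl)peroxy]-4-methyldodec-11-en-2-one | CC(=O)C[C@](OOC(C)(C)OC)(C)CCCCCCC=C | intermediate
16 | methyl 2-(trimethylsilyl)acetate | COC(=O)C[Si](C)(C)C | starting material
17 | lithium (5S)-1-methoxy-5-[(2-methoxypropan-2-yl)peroxy]-3,5-dimethyl-1-oxo-2-(trimethylsilyl)tridec-12-en-3-olate (C2/C3 diastereomers) | [Li+].COC(=O)C([Si](C)(C)C)C(C)([O-])C[C@](OOC(C)(C)OC)(C)CCCCCCC=C | intermediate (not isolated)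
18 | methyl (2E,5S)-5-[(2-methoxypropan-2-yl)peroxy]-3,5-dimethyltrideca-2,12-dienoate | COC(=O)/C=C(\C)C[C@](OOC(C)(C)OC)(C)CCCCCCC=C | intermediate
19 | methyl (2E,5S)-5-hydroperoxy-3,5-dimethyltrideca-2,12-dienoate | COC(=O)/C=C(\C)C[C@](OO)(C)CCCCCCC=C | intermediate
20 | methyl 2-[(3R,5S)-3,5-dimethyl-5-(oct-7-en-1-yl)-1,2-dioxolan-3-yl]acetate | C=CCCCCCC[C@@]1(C)C[C@](C)(CC(=O)OC)OO1 | intermediate
21 | (2E)-but-2-enal | C/C=C/C=O | starting material
22 | methyl 2-[(3R,5S)-3,5-dimethyl-5-[(7E)-9-oxonon-7-en-1-yl]-1,2-dioxolan-3-yl]acetate | O=C/C=C/CCCCCC[C@@]1(C)C[C@](C)(CC(=O)OC)OO1 | intermediate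
23 | (3Z)-hex-3-en-1-ol | CC/C=C\CCO | starting material
24 | 1,3-benzothiazole-2-thiol | Sc1nc2ccccc2s1 | starting material
25 | 2-{[(3Z)-hex-3-en-1-yl]sulfanyl}-1,3-benzothiazole | CC/C=C\CCSc1nc2ccccc2s1 | intermediate
26 | 2-{[(3Z)-hex-3-en-1-yl]sulfonyl}-1,3-benzothiazole | CC/C=C\CCS(=O)(=O)c1nc2ccccc2s1 | intermediate
27 | sodium alkoxide of methyl 2-[(3R,5S)-5-[(7E,12Z)-10-(1,3-benzothiazol-2-ylsulfonyl)-9-hydroxypentadeca-7,12-dien-1-yl]-3,5-dimethyl-1,2-dioxolan-3-yl]acetate (C9'/C10' diastereomers) | [Na+].CC/C=C\CC(S(=O)(=O)c1nc2ccccc2s1)C([O-])/C=C/CCCCCC[C@@]1(C)C[C@](C)(CC(=O)OC)OO1 | intermediate (not isolated)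
28 | methyl 2-[(3R,5S)-3,5-dimethyl-5-[(7E,9E,12Z)-pentadeca-7,9,12-trien-1-yl]-1,2-dioxolan-3-yl]acetate | CC/C=C\C/C=C/C=C/CCCCCC[C@@]1(C)C[C@](C)(CC(=O)OC)OO1 | target

**Count**
Total steps: 17. Longest linear sequence: 15 (steps 1–14 and 17); the sulfone arm is steps 15–16.

**Steps most likely to fail**

1. Step 13 – ring closure with little or no facial preference at C3. The 1,3-induction may leave the two epimers in comparable amounts, and reversible addition can hold them there, so much material would have to be separated and recycled.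
Fallback: set out from ketone 15 and create the C3 stereocentre by C–C instead of C–O bond formation. Acidic methanol (p-toluenesulfonic acid, MeOH, rt) exchanges the peroxyketal, and the freed hydroperoxy ketone closes to the hemiperketal (5S)-3,5-dimethyl-5-(oct-7-en-1-yl)-1,2-dioxolan-3-ol F1. In the same flask F1 is ketalised to (5S)-3-methoxy-3,5-dimethyl-5-(oct-7-en-1-yl)-1,2-dioxolane F2. TiCl4 in CH2Cl2 at −78 °C ionises F2 to the cyclic peroxycarbenium ion, which is trapped by 1-methoxy-1-(trimethylsilyloxy)ethene. Irreversible attack on the planar cation anti to the longer C5 substituent should favour 20, where the route is rejoined. This is the established Lewis-acid substitution of 3-alkoxy-1,2-dioxolanes by silyl ketene acetals.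

2. Step 11 – loss of the peroxy group during olefination. Enolisation of the ketone towards C4, during the addition or while the mixture warms for the silanolate elimination, would expel the β-peroxy group (E1cB or epoxide formation). The hindered carbonyl may also simply be enolised at the methyl group and returned unchanged.
Fallback: set out from 15 and separate C–C from C=C bond formation. The lithium enolate of methyl acetate (LiN(iPr)2, THF, −78 °C) is added and the mixture is quenched at −78 °C with AcOH. This gives the aldol methyl (5S)-3-hydroxy-5-[(2-methoxypropan-2-yl)peroxy]-3,5-dimethyltridec-12-enoate F3, a stable adduct that no longer contains the ketone. Trifluoroacetylation ((CF3CO)2O, pyridine, 0 °C) gives methyl (5S)-5-[(2-methoxypropan-2-yl)peroxy]-3,5-dimethyl-3-(trifluoroacetoxy)tridec-12-enoate F4. DBU then removes trifluoroacetate by E1cB through the ester enolate and delivers 18, where the route is rejoined.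

3. Step 17 – base-triggered events on the finished ring. Deprotonation α to the ester would open the dioxolane by retro-Michael elimination and scramble C3 on re-closure. The skipped triene could also drift into conjugation, and the (9E)-selectivity may be incomplete with isomers that are hard to separate.
Fallback: set out from 20 and build the diene by cross-coupling two alkenes of fixed geometry. Cross-metathesis of 20 with 4,4,5,5-tetramethyl-2-vinyl-1,3,2-dioxaborolane (same catalyst as step 14) gives methyl 2-[(3R,5S)-3,5-dimethyl-5-[(7E)-8-(4,4,5,5-tetramethyl-1,3,2-dioxaborolan-2-yl)oct-7-en-1-yl]-1,2-dioxolan-3-yl]acetate F5. Separately, 23 is oxidised (Dess–Martin periodinane, pyridine) to (3Z)-hex-3-enal F6, which is used at once in a Takai olefination (CrCl2, CHI3, THF, 0 °C) to give (1E,4Z)-1-iodohepta-1,4-diene F7. Suzuki–Miyaura coupling of F5 with F7 (Pd(PPh3)4, aqueous K3PO4, THF, rt) joins C8' to C9' with retention at both alkenes and gives the target 28 directly.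

**Further compounds**
F1 | step 13 | (5S)-3,5-dimethyl-5-(oct-7-en-1-yl)-1,2-dioxolan-3-ol (C3 epimers) | CC1(O)C[C@](C)(CCCCCCC=C)OO1
F2 | step 13 | (5S)-3-methoxy-3,5-dimethyl-5-(oct-7-en-1-yl)-1,2-dioxolane (C3 epimers) | COC1(C)C[C@](C)(CCCCCCC=C)OO1
F3 | step 11 | methyl (5S)-3-hydroxy-5-[(2-methoxypropan-2-yl)peroxy]-3,5-dimethyltridec-12-enoate (C3 epimers) | COC(=O)CC(C)(O)C[C@](OOC(C)(C)OC)(C)CCCCCCC=C
F4 | step 11 | methyl (5S)-5-[(2-methoxypropan-2-yl)peroxy]-3,5-dimethyl-3-(trifluoroacetoxy)tridec-12-enoate (C3 epimers) | COC(=O)CC(C)(OC(=O)C(F)(F)F)C[C@](OOC(C)(C)OC)(C)CCCCCCC=C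
F5 | step 17 | methyl 2-[(3R,5S)-3,5-dimethyl-5-[(7E)-8-(4,4,5,5-tetramethyl-1,3,2-dioxaborolan-2-yl)oct-7-en-1-yl]-1,2-dioxolan-3-yl]acetate | CC1(C)OB(/C=C/CCCCCC[C@@]2(C)C[C@](C)(CC(=O)OC)OO2)OC1(C)C
F6 | step 17 | (3Z)-hex-3-enal | CC/C=C\CC=O
F7 | step 17 | (1E,4Z)-1-iodohepta-1,4-diene | CC/C=C\C/C=C/I
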